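**Retrosynthetic overview**
1. Tangeretin ⇒ (E)-2'-hydroxy-3',4',5',6',4-pentamethoxychalcone by opening the O1–C2 bond and removing the C2=C3 unsaturation. The pyranone C ring is the only ring built, and it is built last.
2. Chalcone ⇒ 2'-hydroxy-3',4',5',6'-tetramethoxyacetophenone + 4-methoxybenzaldehyde. This is the key C–C bond, made by an intermolecular Claisen–Schmidt aldol condensation.
3. Acetophenone ⇒ 2,3,4,5-tetramethoxyphenyl acetate (Fries rearrangement into the only free ring position) ⇒ 2,3,4,5-tetramethoxyphenol.
4. Tetramethoxyphenol ⇒ 2,3,4,5-tetramethoxybenzaldehyde (Dakin) ⇒ 1,2,3,4-tetramethoxybenzene (Vilsmeier) ⇒ 2,3,4-trimethoxyphenol (O-methylation) ⇒ 2,3,4-trimethoxybenzaldehyde (Dakin).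
5. Rings A and B are bought as benzene rings, so no carbocycle is constructed.

**Assumption:** tangeretin is achiral (no stereocentre, no stereogenic double bond), so "single enantiomer" means the one structure given. The only stereo-elements in the route are the E-alkene of the chalcone and two transient racemic centres, all of which are erased.

**Step 1**
Reactants: 1 2,3,4-trimethoxybenzaldehyde
Product: 3 2,3,4-trimethoxyphenol, via 2,3,4-trimethoxyphenyl formate 2 (not isolated)
Conditions: 30% aq H2O2 (1.3 equiv), cat. conc. H2SO4, MeOH, 0 °C → rt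
Reagents that add atoms: hydrogen peroxide, OO
Why: In this acid-catalysed Dakin (Baeyer–Villiger-type) oxidation the aryl group, made electron-rich by ortho and para methoxy groups, migrates to oxygen to give the formate, which is methanolysed in situ to the phenol.

**Step 2**
Reactants: 3 2,3,4-trimethoxyphenol
Product: 4 1,2,3,4-tetramethoxybenzene
Conditions: MeI (1.5 equiv), K2CO3 (2 equiv), acetone, reflux
Reagents that add atoms: iodomethane, CI
Why: Williamson O-methylation of the only acidic site proceeds cleanly by SN2 of the phenolate on MeI.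

**Step 3**
Reactants: 4 1,2,3,4-tetramethoxybenzene
Product: 6 2,3,4,5-tetramethoxybenzaldehyde, via aryl iminium salt 5 (not isolated)
Conditions: POCl3 (2 equiv), DMF, 0 °C → 80 °C; then ice/H2O
Reagents that add atoms: N,N-dimethylformamide, CN(C)C=O; water, O
Why: In this Vilsmeier–Haack formylation the two free positions of the C2v-symmetric arene are equivalent and each is ortho/para-activated, so one regioisomer forms, and the iminium or formyl group then blocks a second attack.

**Step 4**
Reactants: 6 2,3,4,5-tetramethoxybenzaldehyde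
Product: 8 2,3,4,5-tetramethoxyphenol, via 2,3,4,5-tetramethoxyphenyl formate 7 (not isolated)
Conditions: 30% aq H2O2 (1.2 equiv), cat. conc. H2SO4, MeOH, 0 °C → rt
Reagents that add atoms: hydrogen peroxide, OO
Why: This second acid-catalysed Dakin oxidation again relies on aryl migration promoted by ortho and para methoxy groups, and limiting the peroxide at low temperature stops the reaction at the phenol rather than the quinone.

**Step 5**
Reactants: 8 2,3,4,5-tetramethoxyphenol
Product: 9 2,3,4,5-tetramethoxyphenyl acetate
Conditions: Ac2O (1.5 equiv), pyridine, cat. DMAP, CH2Cl2, rt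
Reagents that add atoms: acetic anhydride, CC(=O)OC(C)=O
Why: DMAP-catalysed O-acylation of the single hydroxyl group is essentially quantitative and also protects the oxidation-prone phenol for storage.

**Step 6**
Reactants: 9 2,3,4,5-tetramethoxyphenyl acetate
Product: 11 1-(2-hydroxy-3,4,5,6-tetramethoxyphenyl)ethan-1-one, via difluoroboron chelate 10 (not isolated)
Conditions: BF3·OEt2 (3 equiv), AcOH, 80 °C; then H2O, rt → 50 °C
Reagents that add atoms: none
Why: In this Fries rearrangement the acylium ion can enter only the one free ring carbon, which lies ortho to the oxygen, the product is held as its stable six-membered BF2 chelate until water releases it, and AcOH/BF3 re-acylates any phenol that loses its acetyl group.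

**Step 7**
Reactants: 11 1-(2-hydroxy-3,4,5,6-tetramethoxyphenyl)ethan-1-one; 12 4-methoxybenzaldehyde
Product: 14 (E)-2'-hydroxy-3',4',5',6',4-pentamethoxychalcone, via racemic aldol adduct 13 (not isolated)
Conditions: 12 (1.2 equiv), 50% aq KOH (10 equiv), EtOH, rt, 24–48 h; then ice/dil. HCl
Reagents that add atoms: none
Why: In this intermolecular Claisen–Schmidt aldol condensation the methyl ketone enolate adds to the non-enolisable aldehyde and E1cB loss of water gives the conjugated enone, whose E geometry is thermodynamically set and whose aldol stereocentre is destroyed.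

**Step 8**
Reactants: 14 (E)-2'-hydroxy-3',4',5',6',4-pentamethoxychalcone
Product: 16 tangeretin, via racemic flavanone 15 (not isolated)
Conditions: I2 (10 mol%), DMSO, 120 °C, 2–4 h
Reagents that add atoms: none
Why: In this I2/DMSO oxidative cyclisation the 2'-phenol closes onto the enone by 6-endo oxa-Michael addition to the flavanone, iodine dehydrogenates C2–C3, and DMSO re-oxidises the HI, so the transient C2 centre vanishes and the achiral flavone results.

**Compound list**
1 | 2,3,4-trimethoxybenzaldehyde | COc1ccc(C=O)c(OC)c1OC | starting material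
2 | 2,3,4-trimethoxyphenyl formate | COc1ccc(OC=O)c(OC)c1OC | intermediate (not isolated)
3 | 2,3,4-trimethoxyphenol | COc1ccc(O)c(OC)c1OC | intermediate
4 | 1,2,3,4-tetramethoxybenzene | COc1ccc(OC)c(OC)c1OC | intermediate
5 | N,N-dimethyl-(2,3,4,5-tetramethoxyphenyl)methaniminium dichlorophosphate | COc1cc(C=[N+](C)C)c(OC)c(OC)c1OC.[O-]P(=O)(Cl)Cl | intermediate (not isolated)
6 | 2,3,4,5-tetramethoxybenzaldehyde | COc1cc(C=O)c(OC)c(OC)c1OC | intermediate
7 | 2,3,4,5-tetramethoxyphenyl formate | COc1cc(OC=O)c(OC)c(OC)c1OC | intermediate (not isolated)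
8 | 2,3,4,5-tetramethoxyphenol | COc1cc(O)c(OC)c(OC)c1OC | intermediate
9 | 2,3,4,5-tetramethoxyphenyl acetate | COc1cc(OC(C)=O)c(OC)c(OC)c1OC | intermediate
10 | O,O-difluoroboron chelate of the o-hydroxyaryl methyl ketone (2,2-difluoro-5,6,7,8-tetramethoxy-4-methyl-1,3,2-benzodioxaborinine zwitterion) | CC1=[O+][B-](F)(F)Oc2c(OC)c(OC)c(OC)c(OC)c12 | intermediate (not isolated)
11 | 1-(2-hydroxy-3,4,5,6-tetramethoxyphenyl)ethan-1-one | CC(=O)c1c(O)c(OC)c(OC)c(OC)c1OC | intermediate
12 | 4-methoxybenzaldehyde | COc1ccc(C=O)cc1 | starting material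
13 | 3-hydroxy-1-(2-hydroxy-3,4,5,6-tetramethoxyphenyl)-3-(4-methoxyphenyl)propan-1-one, racemic | COc1ccc(cc1)C(O)CC(=O)c1c(O)c(OC)c(OC)c(OC)c1OC | intermediate (not isolated)
14 | (E)-1-(2-hydroxy-3,4,5,6-tetramethoxyphenyl)-3-(4-methoxyphenyl)prop-2-en-1-one | COc1ccc(/C=C/C(=O)c2c(O)c(OC)c(OC)c(OC)c2OC)cc1 | intermediate
15 | 5,6,7,8-tetramethoxy-2-(4-methoxyphenyl)chroman-4-one, racemic | COc1ccc(cc1)C1CC(=O)c2c(OC)c(OC)c(OC)c(OC)c2O1 | intermediate (not isolated)
16 | tangeretin, 5,6,7,8-tetramethoxy-2-(4-methoxyphenyl)-4H-chromen-4-one | COc1ccc(-c2cc(=O)c3c(OC)c(OC)c(OC)c(OC)c3o2)cc1 | target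

**Total step count:** 8. **Longest linear sequence:** 8 steps (1 → 16); 12 is bought and enters at step 7.

**Three steps most likely to fail**

**Step 3 (Vilsmeier formylation).** The two inner methoxy groups of 4 are twisted out of conjugation. The arene is therefore less nucleophilic than it looks, and hot POCl3 may stall or cleave the ether next to the new formyl group. The fallback sets out from 4 and comes back at 8, so it also bypasses step 4. Directed ortho-metalation with n-BuLi/TMEDA in THF at 0 °C gives (2,3,4,5-tetramethoxyphenyl)lithium F1; the two free positions are equivalent. Trapping with B(OMe)3 at −78 °C and acidifying with dilute HCl gives (2,3,4,5-tetramethoxyphenyl)boronic acid F2. Ipso-hydroxylation with H2O2 in AcOH/THF at 0 °C → rt then delivers phenol 8.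

**Step 6 (Fries rearrangement).** The acetyl group has to enter a position flanked on both sides. BF3 at 80 °C can also cleave the methoxy group ortho to the new carbonyl, giving the 2,6-dihydroxy ketone. The fallback sets out from 8, comes back at 11, and uses carbanion chemistry instead of a Lewis acid.
- Treating 8 with MOMCl/i-Pr2NEt in CH2Cl2 gives 1-(methoxymethoxy)-2,3,4,5-tetramethoxybenzene F3.
- n-BuLi in THF at 0 °C removes the only ring proton, which both OMOM and OMe direct to, giving [2-(methoxymethoxy)-3,4,5,6-tetramethoxyphenyl]lithium F4.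
- Adding N-methoxy-N-methylacetamide at −78 °C and quenching with cold dilute HCl gives 1-[2-(methoxymethoxy)-3,4,5,6-tetramethoxyphenyl]ethan-1-one F5.
- Catalytic HCl in MeOH at 40 °C removes the MOM group to give 11.

**Step 8 (I2/DMSO oxidative cyclisation).** HI formed at 120 °C can cleave the peri 5-methoxy group, which is chelation-assisted, and dehydrogenation of 15 may stay incomplete. The fallback sets out from 11, comes back at 16, and needs no oxidation. The dianion of 11 is formed with LiHMDS (3 equiv) in THF at −78 °C. It is C-acylated in an intermolecular Claisen-type condensation with 4-methoxybenzoyl chloride and then quenched with dilute HCl. This gives 1-(2-hydroxy-3,4,5,6-tetramethoxyphenyl)-3-(4-methoxyphenyl)propane-1,3-dione F6. Cyclodehydration with catalytic H2SO4 in AcOH at 95 °C gives tangeretin 16.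

**Further compounds**
F1 | step 3 | (2,3,4,5-tetramethoxyphenyl)lithium | [Li]c1cc(OC)c(OC)c(OC)c1OC
F2 | step 3 | (2,3,4,5-tetramethoxyphenyl)boronic acid | OB(O)c1cc(OC)c(OC)c(OC)c1OC
F3 | step 6 | 1-(methoxymethoxy)-2,3,4,5-tetramethoxybenzene | COCOc1cc(OC)c(OC)c(OC)c1OC
F4 | step 6 | [2-(methoxymethoxy)-3,4,5,6-tetramethoxyphenyl]lithium | [Li]c1c(OC)c(OC)c(OC)c(OC)c1OCOC
F5 | step 6 | 1-[2-(methoxymethoxy)-3,4,5,6-tetramethoxyphenyl]ethan-1-one | CC(=O)c1c(OC)c(OC)c(OC)c(OC)c1OCOC
F6 | step 8 | 1-(2-hydroxy-3,4,5,6-tetramethoxyphenyl)-3-(4-methoxyphenyl)propane-1,3-dione | COc1ccc(cc1)C(=O)CC(=O)c1c(O)c(OC)c(OC)c(OC)c1OC
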